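**Strategy.** The cyclohexenone ring of zeylenone (C1–C6; C1 = carbinol carbon bearing CH2OBz, C2 = ketone, C3=C4, C5–OBz, C6–OH) contains a tertiary α-ketol, C1(OH)–C2(=O). Undoing an α-ketol (acyloin) shift of the C1–C6 bond back to C2 shrinks this ring to a cyclopentene. That cyclopentene carries C1 as an exocyclic benzoyloxyacetyl ketone on a tertiary allylic carbinol, the corticosteroid side-chain motif. The precursor comes from the D-ribose-derived 4,5-O-isopropylidenecyclopentenone and an acyl anion equivalent. One chelate-controlled 1,2-shift then expands five to six, unveils the conjugated enone and sets quaternary C1. A final Mitsunobu inversion places the C5 benzoate trans to C6–OH.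

Key step: step 4

Remark on numbering: the zeylenone numbering C1–C6 defined above is used for the same atoms in every intermediate.
Assumption: enone 1 is bought as the (3aS,6aS) antipode; both antipodes are catalogue compounds made from D-ribose (C6 and C5 of the target are ribose C3 and C2).

Step 1
Reactants: 1 (3aS,6aS)-2,2-dimethyl-3a,6a-dihydro-4H-cyclopenta[d][1,3]dioxol-4-one; 2 ethyl vinyl ether
Product: 4 (3aS,4R,6aS)-4-(1-ethoxyethenyl)-2,2-dimethyl-3a,6a-dihydro-4H-cyclopenta[d][1,3]dioxol-4-ol, via 1-ethoxyvinyllithium 3 (not isolated)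
Conditions: 2, t-BuLi, THF, −78 → 0 °C; then 1, THF, −78 °C; aq NH4Cl
Reagents that add atoms: none
Why: 1,2-addition of a hard α-alkoxyvinyllithium (acyl anion equivalent) to the enone carbonyl should occur on the convex face anti to the acetonide, which sets C2 with its OH cis to the two ring oxygens and the future acyl group trans to them.

Step 2
Reactants: 4 (3aS,4R,6aS)-4-(1-ethoxyethenyl)-2,2-dimethyl-3a,6a-dihydro-4H-cyclopenta[d][1,3]dioxol-4-ol
Product: 6 2-hydroxy-1-[(3aS,4R,6aS)-4-hydroxy-2,2-dimethyl-3a,6a-dihydro-4H-cyclopenta[d][1,3]dioxol-4-yl]ethan-1-one, via ethyl hemiketal 5 (not isolated)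
Conditions: OsO4 (2 mol %), NMO (1.05 equiv), pyridine (cat.), acetone/H2O, 0 °C
Reagents that add atoms: osmium tetroxide (catalytic oxygen carrier) O=[Os](=O)(=O)=O; N-methylmorpholine N-oxide C[N+]1([O-])CCOCC1; water O
Why: In this Upjohn dihydroxylation the electron-rich 1,1-disubstituted enol ether should react far faster than the hindered, inductively deactivated ring alkene, and hemiketal 5 loses ethanol to give the hydroxymethyl ketone without creating a lasting stereocentre.

Step 3
Reactants: 6 2-hydroxy-1-[(3aS,4R,6aS)-4-hydroxy-2,2-dimethyl-3a,6a-dihydro-4H-cyclopenta[d][1,3]dioxol-4-yl]ethan-1-one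
Product: 7 2-[(3aS,4R,6aS)-4-hydroxy-2,2-dimethyl-3a,6a-dihydro-4H-cyclopenta[d][1,3]dioxol-4-yl]-2-oxoethyl benzoate
Conditions: BzCl (1.05 equiv), pyridine, CH2Cl2, −20 °C
Reagents that add atoms: benzoyl chloride O=C(Cl)c1ccccc1
Why: Selective O-acylation should take only the primary alcohol, because the tertiary C2 carbinol is too hindered to be benzoylated at low temperature.

Step 4
Reactants: 7 2-[(3aS,4R,6aS)-4-hydroxy-2,2-dimethyl-3a,6a-dihydro-4H-cyclopenta[d][1,3]dioxol-4-yl]-2-oxoethyl benzoate
Product: 8 [(3aS,4S,7aS)-4-hydroxy-2,2-dimethyl-5-oxo-3a,4,5,7a-tetrahydro-1,3-benzodioxol-4-yl]methyl benzoate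
Conditions: Sc(OTf)3 (15 mol %), 4 Å MS, toluene, 60 °C
Reagents that add atoms: none
Why: Sc(III) clamps the C2 hydroxyl and the C1 ketone oxygen of 7 in a five-membered chelate, and the C2–C6 σ-bond then shifts suprafacially from the carbinol carbon C2 to the activated carbonyl carbon C1 while C2–O becomes the new ketone (α-ketol or acyloin rearrangement). The closest known reaction type is the Lewis-acid D-homoannulation of 17α-hydroxy-21-acyloxy-20-ketosteroids, in which the same 1-hydroxycyclopentyl acyloxymethyl ketone grows into a 2-hydroxy-2-(acyloxymethyl)cyclohexanone, and metal-chelate shifts of ketoses to 2-C-hydroxymethylaldoses show that an oxygen-bearing carbon migrates well. The six-membered ring C1–C6 is not closed by an exo or endo cyclisation but by a concerted 1,2-shift through a three-centre C2–C6–C1 transition state that inserts C1 into the cyclopentene, so C6 migrates with retention and C5 is untouched. The only new stereocentre, C1, is controlled by the chelate and by the C2 configuration from step 1: with O–C2–C1=O held syn-periplanar and the acyl group on the face opposite the acetonide, C6 can reach only the carbonyl face that places the new C1–OH cis to the C6 oxygen (1S), while C2 itself becomes the planar ketone. The step needs migration of C6 and not of the vinylic C3; this is secured because leaving C3=C4 on C2 develops enone conjugation in the transition state and in the product (vinyl carbons are likewise reluctant migrators in diazoalkane homologations of enones), and because the reversible ketol manifold drains to the conjugated six-membered isomer. Ionisation of the tertiary allylic alcohol is held back by the adjacent ketone, and the anhydrous, non-basic catalyst should leave acetonide and benzoate in place.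

Step 5
Reactants: 8 [(3aS,4S,7aS)-4-hydroxy-2,2-dimethyl-5-oxo-3a,4,5,7a-tetrahydro-1,3-benzodioxol-4-yl]methyl benzoate
Product: 9 [(1S,5S,6S)-1,5,6-trihydroxy-2-oxocyclohex-3-en-1-yl]methyl benzoate
Conditions: TFA/H2O (9:1), CH2Cl2, 0 °C → rt
Reagents that add atoms: none
Why: Acid hydrolysis of the isopropylidene acetal breaks no C–O bond at a stereocentre, so the all-cis triol should result with benzoate, enone and ketol intact.

Step 6
Reactants: 9 [(1S,5S,6S)-1,5,6-trihydroxy-2-oxocyclohex-3-en-1-yl]methyl benzoate
Product: 10 zeylenone, [(1S,5R,6S)-5-(benzoyloxy)-1,6-dihydroxy-2-oxocyclohex-3-en-1-yl]methyl benzoate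
Conditions: PPh3, DIAD (1.2 equiv each, betaine preformed), toluene/THF, −20 °C; then 9, BzOH (1.2 equiv), −20 → 0 °C
Reagents that add atoms: benzoic acid O=C(O)c1ccccc1
Why: In this Mitsunobu esterification benzoate should displace the oxyphosphonium group by SN2 at the allylic, least hindered secondary carbinol C5 and invert it (5S → 5R), giving the benzoate trans to C6–OH, while the neopentyl-type C6–OH and the tertiary C1–OH stay untouched.

**Compound list**
1 | (3aS,6aS)-2,2-dimethyl-3a,6a-dihydro-4H-cyclopenta[d][1,3]dioxol-4-one | CC1(C)O[C@H]2C=CC(=O)[C@H]2O1 | starting material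
2 | ethyl vinyl ether | C=COCC | starting material
3 | 1-ethoxyvinyllithium | [Li]C(=C)OCC | intermediate
4 | (3aS,4R,6aS)-4-(1-ethoxyethenyl)-2,2-dimethyl-3a,6a-dihydro-4H-cyclopenta[d][1,3]dioxol-4-ol (OH cis to the ring oxygens) | CC1(C)O[C@H]2C=C[C@](O)(C(=C)OCC)[C@H]2O1 | intermediate
5 | (3aS,4R,6aS)-4-(1-ethoxy-1,2-dihydroxyethyl)-2,2-dimethyl-3a,6a-dihydro-4H-cyclopenta[d][1,3]dioxol-4-ol (hemiketal carbon undefined) | CC1(C)O[C@H]2C=C[C@](O)(C(O)(CO)OCC)[C@H]2O1 | intermediate
6 | 2-hydroxy-1-[(3aS,4R,6aS)-4-hydroxy-2,2-dimethyl-3a,6a-dihydro-4H-cyclopenta[d][1,3]dioxol-4-yl]ethan-1-one | CC1(C)O[C@H]2C=C[C@](O)(C(=O)CO)[C@H]2O1 | intermediate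
7 | 2-[(3aS,4R,6aS)-4-hydroxy-2,2-dimethyl-3a,6a-dihydro-4H-cyclopenta[d][1,3]dioxol-4-yl]-2-oxoethyl benzoate | CC1(C)O[C@H]2C=C[C@](O)(C(=O)COC(=O)c3ccccc3)[C@H]2O1 | intermediate
8 | [(3aS,4S,7aS)-4-hydroxy-2,2-dimethyl-5-oxo-3a,4,5,7a-tetrahydro-1,3-benzodioxol-4-yl]methyl benzoate | O=C(OC[C@@]1(O)C(=O)C=C[C@@H]2OC(C)(C)O[C@H]12)c1ccccc1 | intermediate
9 | [(1S,5S,6S)-1,5,6-trihydroxy-2-oxocyclohex-3-en-1-yl]methyl benzoate (all-cis triol) | O=C(OC[C@@]1(O)C(=O)C=C[C@H](O)[C@@H]1O)c1ccccc1 | intermediate
10 | zeylenone, [(1S,5R,6S)-5-(benzoyloxy)-1,6-dihydroxy-2-oxocyclohex-3-en-1-yl]methyl benzoate | O=C(OC[C@@]1(O)C(=O)C=C[C@@H](OC(=O)c2ccccc2)[C@@H]1O)c1ccccc1 | target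

Total step count: 6. Longest linear sequence: 6.

**Steps most likely to fail**

Step 4. The vinylic carbon C3 may shift in competition with C6. Part of the material may also react through the non-chelated rotamer, which erodes control at C1. A slow turnover could give the Lewis acid time to attack the allylic acetonide.
Fallback: setting out from 7, the sp2 competitor is removed before the ring is expanded. Diimide (2-nitrobenzenesulfonyl hydrazide, Et3N, CH2Cl2) saturates C3=C4 without allylic hydrogenolysis and gives the saturated cyclopentane ketol F1. The chelate-controlled ketol shift (Sc(OTf)3, or Al(Ot-Bu)3 in warm toluene) is then run on F1. There the oxygen-bearing C6 competes only with an unactivated CH2, and the shift should give the saturated ring-expanded hydroxy ketone F2. IBX dehydrogenation (DMSO, 70 °C) can enolise only towards C3, because C1 is quaternary, so it reinstalls C3=C4 and comes back to the route at 8.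

Step 6. Site selectivity among the three hydroxyls may be poor, or a cyclic phosphorane of a cis-diol may form and stall the reaction. The activated γ-position of the enone may also eliminate towards aromatisation instead of undergoing clean inversion.
Fallback: setting out from 7, the inversion is moved ahead of the ring expansion, where the leaving group sits on a plain cyclopentenyl carbinol with no enone. Aqueous TFA removes the acetonide and gives the cyclopentene triol F3. Mitsunobu benzoylation (PPh3, DIAD, BzOH) at its allylic C5–OH gives the trans hydroxy benzoate F4. The Sc(III) ketol shift of step 4 applied to F4 then comes back to the route directly at 10.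

Step 2. The acid-labile enol ether may hydrolyse to the methyl ketone, or the ring alkene may be over-oxidised, so that chemoselectivity is lost.
Fallback: setting out from 1, ethynylmagnesium bromide (THF, −78 °C) adds on the convex face and gives the ethynyl carbinol F5. Hypervalent iodine oxidation of this ethynylcarbinol (PhI(O2CCF3)2, MeCN/H2O, 60 °C) converts the terminal alkyne into the hydroxymethyl ketone. This comes back to the route at 6 without any osmium or enol ether chemistry.

**Further compounds**
F1 | step 4 | 2-[(3aS,4R,6aS)-4-hydroxy-2,2-dimethyltetrahydro-4H-cyclopenta[d][1,3]dioxol-4-yl]-2-oxoethyl benzoate (C3,C4-dihydro-7) | CC1(C)O[C@H]2CC[C@](O)(C(=O)COC(=O)c3ccccc3)[C@H]2O1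
F2 | step 4 | [(3aS,4S,7aS)-4-hydroxy-2,2-dimethyl-5-oxohexahydro-1,3-benzodioxol-4-yl]methyl benzoate (C3,C4-dihydro-8) | O=C(OC[C@@]1(O)C(=O)CC[C@@H]2OC(C)(C)O[C@H]12)c1ccccc1
F3 | step 6 | 2-oxo-2-[(1R,4S,5S)-1,4,5-trihydroxycyclopent-2-en-1-yl]ethyl benzoate (all-cis triol) | O[C@H]1C=C[C@](O)(C(=O)COC(=O)c2ccccc2)[C@H]1O
F4 | step 6 | the C5-inverted monobenzoate of F3, with C5–OBz trans to C6–OH and C2–OH cis to C6–OH | O=C(O[C@@H]1C=C[C@](O)(C(=O)COC(=O)c2ccccc2)[C@H]1O)c1ccccc1
F5 | step 2 | (3aS,4S,6aS)-4-ethynyl-2,2-dimethyl-3a,6a-dihydro-4H-cyclopenta[d][1,3]dioxol-4-ol | CC1(C)O[C@H]2C=C[C@](O)(C#C)[C@H]2O1
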